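## Retrosynthetic overview

1. Amaurone B 24 ⇐ all-cis tetraol 23 (acetylation of the two secondary OH) ⇐ ene-diol 21 (hydroxyl-directed syn-dihydroxylation) ⇐ rac-20 (kinetic resolution).
2. rac-20 ⇐ endoperoxide 19 (O–O reduction) ⇐ cyclohexadiene 18, by [4+2] addition of singlet oxygen anti to the two cis ring substituents.
3. 18 ⇐ linear hexaene 17 by thermal disrotatory 6π-electrocyclisation of its (8E,10Z,12E)-triene end; 17 ⇐ Suzuki union of tetraenyl boronate 16 with (Z)-dienyl iodide 2 (from tiglic aldehyde 1).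
4. 16 ⇐ vinylogous aldol condensation of ethylpyranone 7 (from triketide ester 5 by enol-lactonisation and O-methylation) with trienal boronate 12 (from alkyne 8 by hydroboration and two Wittig homologations).
5. Ring order: pyranone (step 3), cyclohexadiene (step 9), transient 2,3-dioxabicyclo[2.2.2]octene (step 10, opened again).

## Assumptions

- Presumed biosynthesis: linear hexaene pyranone → 6π-electrocyclisation → O2 [4+2] endoperoxide → O–O opening and cis-hydroxylation on the same face → O-acetylation.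
- Racemates are written as the two enantiomers joined by a dot.
- The antipode of the acyl-transfer catalyst in step 11 is the one that acetylates the unnatural enantiomer faster; it is fixed by a trial run on the racemate and written here as the (−)-antipode.

## Route

Step 1
Reactants: 1 (E)-2-methylbut-2-enal
Product: 2 (2Z,4E)-2-iodo-4-methylhexa-2,4-diene
Conditions: EtPPh3I, n-BuLi, THF, 0 → 23 °C; I2, −78 °C; NaHMDS, −20 °C; then 1, −78 → −20 °C, dark
Reagents that add atoms: ethyltriphenylphosphonium iodide CC[P+](c1ccccc1)(c1ccccc1)c1ccccc1.[I-]; iodine II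
Why: Stork–Zhao-type Wittig olefination with the non-stabilised α-iodoethylidene ylide proceeds under kinetic control through the cis-oxaphosphetane, so iodine ends up cis to the dienyl chain (2Z) while the existing E alkene is untouched.

Step 2
Reactants: 3 methyl 2-methyl-3-oxopentanoate
Product: 5 methyl 2,4-dimethyl-3,5-dioxoheptanoate, via ketoester dianion 4 (not isolated)
Conditions: NaH, THF, 0 °C; n-BuLi, −10 °C; EtC(O)N(OMe)Me, −78 → 0 °C; aq. HCl
Reagents that add atoms: N-methoxy-N-methylpropanamide CCC(=O)N(C)OC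
Why: Huckin–Weiler γ-acylation, in which the more reactive C4 terminus of the β-ketoester dianion attacks the Weinreb amide, whose chelated tetrahedral adduct prevents over-addition, and no stereocentre of consequence is formed.

Step 3
Reactants: 5 methyl 2,4-dimethyl-3,5-dioxoheptanoate
Product: 6 6-ethyl-4-hydroxy-3,5-dimethyl-2H-pyran-2-one
Conditions: DBU, toluene, 110 °C; aq. HCl
Reagents that add atoms: none
Why: Base-mediated enol-lactonisation (the laboratory counterpart of triketide pyranone release) closes the 4-hydroxy-2-pyranone with loss of methanol.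

Step 4
Reactants: 6 6-ethyl-4-hydroxy-3,5-dimethyl-2H-pyran-2-one
Product: 7 2-ethyl-6-methoxy-3,5-dimethyl-4H-pyran-4-one
Conditions: MeOTf, CH2Cl2, 23 °C; sat. aq. NaHCO3
Reagents that add atoms: methyl triflate COS(=O)(=O)C(F)(F)F
Why: Beak-type O-methylation, in which the hard methylating agent alkylates the lactone carbonyl oxygen and loss of the 4-OH proton from the 2-methoxypyrylium gives the α-methoxy-γ-pyranone instead of the 4-methoxy-α-pyranone.

Step 5
Reactants: 8 3,3-diethoxyprop-1-yne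
Product: 10 (E)-3-(4,4,5,5-tetramethyl-1,3,2-dioxaborolan-2-yl)prop-2-enal, via boryl acetal 9 (not isolated)
Conditions: HBpin, Cp2Zr(H)Cl (5 mol %), Et3N (10 mol %), neat, 60 °C; then H2O, Amberlyst-15, acetone, 23 °C
Reagents that add atoms: pinacolborane [H]B1OC(C)(C)C(C)(C)O1; water O
Why: Zirconium-catalysed hydroboration adds H–B syn and anti-Markovnikov to the terminal alkyne to give the (E)-alkenylboronate, and mild acid hydrolysis of the acetal releases the enal.

Step 6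
Reactants: 10 (E)-3-(4,4,5,5-tetramethyl-1,3,2-dioxaborolan-2-yl)prop-2-enal
Product: 11 (2E,4E)-2-methyl-5-(4,4,5,5-tetramethyl-1,3,2-dioxaborolan-2-yl)penta-2,4-dienal
Conditions: Ph3P=C(Me)CHO, toluene, 40 °C
Reagents that add atoms: 2-(triphenylphosphoranylidene)propanal CC(C=O)=P(c1ccccc1)(c1ccccc1)c1ccccc1
Why: Wittig olefination with a stabilised formyl ylide is E-selective and stops at the α-branched enal, which is much less electrophilic than 10.

Step 7
Reactants: 11 (2E,4E)-2-methyl-5-(4,4,5,5-tetramethyl-1,3,2-dioxaborolan-2-yl)penta-2,4-dienal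
Product: 12 (2E,4E,6E)-4-methyl-7-(4,4,5,5-tetramethyl-1,3,2-dioxaborolan-2-yl)hepta-2,4,6-trienal
Conditions: Ph3P=CHCHO, toluene, 70 °C
Reagents that add atoms: (triphenylphosphoranylidene)acetaldehyde O=CC=P(c1ccccc1)(c1ccccc1)c1ccccc1
Why: Wittig two-carbon homologation with the stabilised formylmethylene ylide gives the new disubstituted alkene E and leaves the alkenylboronate untouched.

Step 8
Reactants: 7 2-ethyl-6-methoxy-3,5-dimethyl-4H-pyran-4-one; 12 (2E,4E,6E)-4-methyl-7-(4,4,5,5-tetramethyl-1,3,2-dioxaborolan-2-yl)hepta-2,4,6-trienal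
Product: 16 2-methoxy-3,5-dimethyl-6-[(2E,4E,6E,8E)-6-methyl-9-(4,4,5,5-tetramethyl-1,3,2-dioxaborolan-2-yl)nona-2,4,6,8-tetraen-2-yl]-4H-pyran-4-one, via lithiated pyranone 13 (not isolated), via lithium aldolate 14 (not isolated), via allylic mesylate 15 (not isolated)
Conditions: 7, LiHMDS, THF, −78 °C; 12, −78 °C; MsCl, −78 → 0 °C; DBU, 0 → 23 °C, dark
Reagents that add atoms: none
Why: Vinylogous (lateral) aldol addition of the lithiated 6-ethylpyranone to the aldehyde, then mesylation of the aldolate and base-induced E1cB elimination, gives the fully conjugated alkene with the thermodynamically preferred E geometry.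

Step 9
Reactants: 16 2-methoxy-3,5-dimethyl-6-[(2E,4E,6E,8E)-6-methyl-9-(4,4,5,5-tetramethyl-1,3,2-dioxaborolan-2-yl)nona-2,4,6,8-tetraen-2-yl]-4H-pyran-4-one; 2 (2Z,4E)-2-iodo-4-methylhexa-2,4-diene
Product: 18 rac-2-methoxy-3,5-dimethyl-6-{(2E,4E,6E)-6-methyl-7-[(1S*,6S*)-3,5,6-trimethylcyclohexa-2,4-dien-1-yl]hepta-2,4,6-trien-2-yl}-4H-pyran-4-one, via linear hexaene 17 (not isolated)
Conditions: Pd(dppf)Cl2·CH2Cl2 (5 mol %), aq. K3PO4, THF, 40 °C, dark; aqueous layer removed, toluene, 95 °C, 4 h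
Reagents that add atoms: none
Why: Suzuki–Miyaura coupling with retention of both alkene geometries gives the hexaene whose terminal (8E,10Z,12E)-triene is the only one with a Z central bond and therefore the only one able to undergo the thermal, Woodward–Hoffmann-allowed disrotatory 6π-electrocyclisation, which places the side chain and the C6 methyl cis on the new cyclohexadiene (racemic).

Step 10
Reactants: 18 rac-2-methoxy-3,5-dimethyl-6-{(2E,4E,6E)-6-methyl-7-[(1S*,6S*)-3,5,6-trimethylcyclohexa-2,4-dien-1-yl]hepta-2,4,6-trien-2-yl}-4H-pyran-4-one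
Product: 20 rac-(1S*,4R*,5S*,6R*)-6-[(1E,3E,5E)-6-(6-methoxy-3,5-dimethyl-4-oxo-4H-pyran-2-yl)-2-methylhepta-1,3,5-trien-1-yl]-2,4,5-trimethylcyclohex-2-ene-1,4-diol, via bicyclic endoperoxide 19 (not isolated)
Conditions: O2, TPP (1 mol %), CH2Cl2, −20 °C, 590 nm LED; then thiourea, MeOH, 23 °C
Reagents that add atoms: dioxygen O=O
Why: [4+2] cycloaddition of singlet oxygen (Schenck-type photooxygenation) to the s-cis ring diene, far faster than any reaction of the s-trans acceptor-conjugated side-chain triene, occurs on the face anti to the cis C6 methyl and side chain and sets both C–O centres, and thiourea then cleaves only the O–O bond with retention to the cis-1,4-diol.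

Step 11
Reactants: 20 rac-(1S*,4R*,5S*,6R*)-6-[(1E,3E,5E)-6-(6-methoxy-3,5-dimethyl-4-oxo-4H-pyran-2-yl)-2-methylhepta-1,3,5-trien-1-yl]-2,4,5-trimethylcyclohex-2-ene-1,4-diol
Product: 21 (1S,4R,5S,6R)-6-[(1E,3E,5E)-6-(6-methoxy-3,5-dimethyl-4-oxo-4H-pyran-2-yl)-2-methylhepta-1,3,5-trien-1-yl]-2,4,5-trimethylcyclohex-2-ene-1,4-diol
Conditions: (−)-(C5Ph5)Fe(4-dimethylaminopyrindinyl) (2 mol %), Ac2O (0.65 equiv), Et3N (0.65 equiv), t-amyl alcohol, 0 °C, to ca. 60 % conversion; chromatography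
Reagents that add atoms: none
Why: Acylative kinetic resolution of a secondary allylic alcohol with a planar-chiral DMAP catalyst (Fu type), in which the unnatural enantiomer is acetylated faster at its C1 hydroxyl, so the (1S,4R,5S,6R)-diol is recovered in high ee and the absolute configuration of the four ring stereocentres already present is fixed.

Step 12
Reactants: 21 (1S,4R,5S,6R)-6-[(1E,3E,5E)-6-(6-methoxy-3,5-dimethyl-4-oxo-4H-pyran-2-yl)-2-methylhepta-1,3,5-trien-1-yl]-2,4,5-trimethylcyclohex-2-ene-1,4-diol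
Product: 23 (1S,2S,3R,4R,5S,6R)-6-[(1E,3E,5E)-6-(6-methoxy-3,5-dimethyl-4-oxo-4H-pyran-2-yl)-2-methylhepta-1,3,5-trien-1-yl]-2,4,5-trimethylcyclohexane-1,2,3,4-tetrol, via TMEDA osmate ester 22 (not isolated)
Conditions: OsO4 (1.05 equiv), TMEDA (1.1 equiv), CH2Cl2, −78 °C; then sat. aq. Na2SO3, THF, 50 °C
Reagents that add atoms: osmium tetroxide O=[Os](=O)(=O)=O
Why: Donohoe hydrogen-bond-directed dihydroxylation, in which the OsO4·TMEDA complex is held by the two allylic hydroxyls and adds suprafacially ([3+2]) to the ring alkene from their face, which is also the face opposite the C4 methyl, C5 methyl and C6 side chain, so the new C2 and C3 hydroxyls are cis to both older ones while the undirected side-chain alkenes react more slowly.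

Step 13
Reactants: 23 (1S,2S,3R,4R,5S,6R)-6-[(1E,3E,5E)-6-(6-methoxy-3,5-dimethyl-4-oxo-4H-pyran-2-yl)-2-methylhepta-1,3,5-trien-1-yl]-2,4,5-trimethylcyclohexane-1,2,3,4-tetrol
Product: 24 amaurone B
Conditions: Ac2O, pyridine, DMAP (5 mol %), CH2Cl2, 0 → 23 °C
Reagents that add atoms: acetic anhydride CC(=O)OC(C)=O
Why: DMAP-catalysed acetylation esterifies the two equatorial secondary hydroxyls at C1 and C3, whereas the two tertiary hydroxyls at C2 and C4 do not react at room temperature, so no stereocentre is touched.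

## Compound list

1 | (E)-2-methylbut-2-enal (tiglic aldehyde) | C/C=C(\C)C=O | starting material
2 | (2Z,4E)-2-iodo-4-methylhexa-2,4-diene | C/C(I)=C/C(C)=C/C | intermediate
3 | methyl 2-methyl-3-oxopentanoate | CCC(=O)C(C)C(=O)OC | starting material
4 | sodium lithium C2,C4-dianion of 3 | [Na+].[Li+].C[CH-]C(=O)[C-](C)C(=O)OC | intermediate
5 | methyl 2,4-dimethyl-3,5-dioxoheptanoate (stereoisomer and tautomer mixture) | CCC(=O)C(C)C(=O)C(C)C(=O)OC | intermediate
6 | 6-ethyl-4-hydroxy-3,5-dimethyl-2H-pyran-2-one | CCc1oc(=O)c(C)c(O)c1C | intermediate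
7 | 2-ethyl-6-methoxy-3,5-dimethyl-4H-pyran-4-one | CCc1oc(OC)c(C)c(=O)c1C | intermediate
8 | 3,3-diethoxyprop-1-yne | C#CC(OCC)OCC | starting material
9 | (E)-2-(3,3-diethoxyprop-1-en-1-yl)-4,4,5,5-tetramethyl-1,3,2-dioxaborolane | CCOC(OCC)/C=C/B1OC(C)(C)C(C)(C)O1 | intermediate
10 | (E)-3-(4,4,5,5-tetramethyl-1,3,2-dioxaborolan-2-yl)prop-2-enal | O=C/C=C/B1OC(C)(C)C(C)(C)O1 | intermediate
11 | (2E,4E)-2-methyl-5-(4,4,5,5-tetramethyl-1,3,2-dioxaborolan-2-yl)penta-2,4-dienal | O=C/C(C)=C/C=C/B1OC(C)(C)C(C)(C)O1 | intermediate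
12 | (2E,4E,6E)-4-methyl-7-(4,4,5,5-tetramethyl-1,3,2-dioxaborolan-2-yl)hepta-2,4,6-trienal | O=C/C=C/C(C)=C/C=C/B1OC(C)(C)C(C)(C)O1 | intermediate
13 | lithium 1-(6-methoxy-3,5-dimethyl-4-oxo-4H-pyran-2-yl)ethan-1-ide (lithiated 7) | [Li+].C[CH-]c1oc(OC)c(C)c(=O)c1C | intermediate
14 | lithium aldolate of 13 and 12 (diastereomer mixture) | [Li+].[O-]C(/C=C/C(C)=C/C=C/B1OC(C)(C)C(C)(C)O1)C(C)c1oc(OC)c(C)c(=O)c1C | intermediate
15 | methanesulfonate of the aldol adduct (diastereomer mixture) | CS(=O)(=O)OC(/C=C/C(C)=C/C=C/B1OC(C)(C)C(C)(C)O1)C(C)c1oc(OC)c(C)c(=O)c1C | intermediate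
16 | 2-methoxy-3,5-dimethyl-6-[(2E,4E,6E,8E)-6-methyl-9-(4,4,5,5-tetramethyl-1,3,2-dioxaborolan-2-yl)nona-2,4,6,8-tetraen-2-yl]-4H-pyran-4-one | COc1oc(/C(C)=C/C=C/C(C)=C/C=C/B2OC(C)(C)C(C)(C)O2)c(C)c(=O)c1C | intermediate
17 | 2-methoxy-3,5-dimethyl-6-[(2E,4E,6E,8E,10Z,12E)-6,10,12-trimethyltetradeca-2,4,6,8,10,12-hexaen-2-yl]-4H-pyran-4-one | COc1oc(/C(C)=C/C=C/C(C)=C/C=C/C(C)=C\C(C)=C\C)c(C)c(=O)c1C | intermediate
18 | rac-2-methoxy-3,5-dimethyl-6-{(2E,4E,6E)-6-methyl-7-[(1S*,6S*)-3,5,6-trimethylcyclohexa-2,4-dien-1-yl]hepta-2,4,6-trien-2-yl}-4H-pyran-4-one (side chain and C6 methyl cis) | COc1oc(/C(C)=C/C=C/C(C)=C/[C@@H]2[C@H](C)C(C)=CC(C)=C2)c(C)c(=O)c1C.COc1oc(/C(C)=C/C=C/C(C)=C/[C@H]2[C@@H](C)C(C)=CC(C)=C2)c(C)c(=O)c1C | intermediate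
19 | rac-2-methoxy-3,5-dimethyl-6-{(2E,4E,6E)-6-methyl-7-[4,6,8-trimethyl-2,3-dioxabicyclo[2.2.2]oct-5-en-7-yl]hepta-2,4,6-trien-2-yl}-4H-pyran-4-one (peroxide bridge anti to the cis C7 side chain and C8 methyl) | COc1oc(/C(C)=C/C=C/C(C)=C/[C@@H]2[C@H](C)[C@]3(C)C=C(C)[C@H]2OO3)c(C)c(=O)c1C.COc1oc(/C(C)=C/C=C/C(C)=C/[C@H]2[C@@H](C)[C@@]3(C)C=C(C)[C@@H]2OO3)c(C)c(=O)c1C | intermediate
20 | rac-(1S*,4R*,5S*,6R*)-6-[(1E,3E,5E)-6-(6-methoxy-3,5-dimethyl-4-oxo-4H-pyran-2-yl)-2-methylhepta-1,3,5-trien-1-yl]-2,4,5-trimethylcyclohex-2-ene-1,4-diol | COc1oc(/C(C)=C/C=C/C(C)=C/[C@@H]2[C@H](C)[C@@](C)(O)C=C(C)[C@H]2O)c(C)c(=O)c1C.COc1oc(/C(C)=C/C=C/C(C)=C/[C@H]2[C@@H](C)[C@](C)(O)C=C(C)[C@@H]2O)c(C)c(=O)c1C | intermediate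
21 | (1S,4R,5S,6R)-6-[(1E,3E,5E)-6-(6-methoxy-3,5-dimethyl-4-oxo-4H-pyran-2-yl)-2-methylhepta-1,3,5-trien-1-yl]-2,4,5-trimethylcyclohex-2-ene-1,4-diol (single enantiomer) | COc1oc(/C(C)=C/C=C/C(C)=C/[C@@H]2[C@H](C)[C@@](C)(O)C=C(C)[C@H]2O)c(C)c(=O)c1C | intermediate
22 | cyclic osmate(VI) ester of 21 across O2 and O3, chelated by TMEDA | COc1oc(/C(C)=C/C=C/C(C)=C/[C@@H]2[C@H](C)[C@@](C)(O)[C@@H](O[Os-2]3(=O)(=O)(O4)[N+](C)(C)CC[N+]3(C)C)[C@]4(C)[C@H]2O)c(C)c(=O)c1C | intermediate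
23 | (1S,2S,3R,4R,5S,6R)-6-[(1E,3E,5E)-6-(6-methoxy-3,5-dimethyl-4-oxo-4H-pyran-2-yl)-2-methylhepta-1,3,5-trien-1-yl]-2,4,5-trimethylcyclohexane-1,2,3,4-tetrol (all four O cis, opposite the three ring C-substituents at C4, C5, C6) | COc1oc(/C(C)=C/C=C/C(C)=C/[C@@H]2[C@H](C)[C@@](C)(O)[C@@H](O)[C@@](C)(O)[C@H]2O)c(C)c(=O)c1C | intermediate
24 | amaurone B, (1S,2S,3R,4R,5S,6R)-2,4-dihydroxy-6-[(1E,3E,5E)-6-(6-methoxy-3,5-dimethyl-4-oxo-4H-pyran-2-yl)-2-methylhepta-1,3,5-trien-1-yl]-2,4,5-trimethylcyclohexane-1,3-diyl diacetate | COc1oc(/C(C)=C/C=C/C(C)=C/[C@@H]2[C@H](C)[C@@](C)(O)[C@@H](OC(C)=O)[C@@](C)(O)[C@H]2OC(C)=O)c(C)c(=O)c1C | target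

## Step count and risks

Total step count: 13. Longest linear sequence: 9 steps (8 → 24 through steps 5–13; equally 3 → 24 through steps 2–4 and 8–13).

**Step 8 (aldol condensation beside an alkenyl boronate).** The lithiated pyranone or residual amide base may attack boron, and the product is a light-sensitive tetraenyl boronate. The fallback sets out from 7 and comes back at 16, carrying the chain end as a masked aldehyde and installing boron last. Purchased (E)-4,4-dimethoxy-2-methylbut-2-enal F1 is homologated with (triphenylphosphoranylidene)acetaldehyde to (2E,4E)-6,6-dimethoxy-4-methylhexa-2,4-dienal F2. Lithiated pyranone 13 (from 7) adds to it to give the hydroxy acetal aldol adduct F3. p-TsOH in wet acetone then dehydrates the alcohol and hydrolyses the acetal in one operation to the pyranonyl trienal F4. Boron-Wittig olefination of F4 with lithiated bis(pinacolato)borylmethane (CH2(Bpin)2, LiTMP, THF, −78 → 23 °C) gives the (E)-alkenyl boronate 16.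

**Step 9 (Suzuki coupling and 6π-electrocyclisation on the complete polyene).** The long polyenyl boronate may transmetalate slowly or protodeborylate, and the hexaene may degrade before it cyclises. The fallback sets out from 12 and 2 and comes back at 18, reversing the order of events. Boronate 12 is coupled with iodide 2 under the same palladium conditions, and the resulting (2E,4E,6E,8Z,10E)-4,8,10-trimethyldodeca-2,4,6,8,10-pentaenal F5 is heated in toluene to the racemic cis-cyclohexadienyl dienal F6. Lithiated pyranone 13 adds to F6 to give the lithium aldolate F7, which is trapped with MsCl as the mesylate F8 and eliminated with DBU to 18.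

**Step 11 (acylative kinetic resolution).** The selectivity factor on this hindered, doubly flanked cyclohexenol may be too low. The fallback sets out from 20 and comes back at 21 by classical resolution through covalent diastereomers. The secondary hydroxyl of 20 is esterified with (S)-2-methoxy-2-phenylacetic acid (EDC·HCl, DMAP, CH2Cl2, 0 °C). The two esters, the (S)-O-methylmandelate of the natural-series diol F9 and the (S)-O-methylmandelate of the enantiomeric diol F10, are separated by chromatography and assigned by their Δδ values. F9 is cleaved with K2CO3 in MeOH to give 21.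

## Further compounds

F1 | step 8 | (E)-4,4-dimethoxy-2-methylbut-2-enal (purchased) | O=C/C(C)=C/C(OC)OC
F2 | step 8 | (2E,4E)-6,6-dimethoxy-4-methylhexa-2,4-dienal | O=C/C=C/C(C)=C/C(OC)OC
F3 | step 8 | 2-[(4E,6E)-3-hydroxy-8,8-dimethoxy-6-methylocta-4,6-dien-2-yl]-6-methoxy-3,5-dimethyl-4H-pyran-4-one (diastereomer mixture) | COC(OC)/C=C(C)/C=C/C(O)C(C)c1oc(OC)c(C)c(=O)c1C
F4 | step 8 | (2E,4E,6E)-7-(6-methoxy-3,5-dimethyl-4-oxo-4H-pyran-2-yl)-3-methylocta-2,4,6-trienal | COc1oc(/C(C)=C/C=C/C(C)=C/C=O)c(C)c(=O)c1C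
F5 | step 9 | (2E,4E,6E,8Z,10E)-4,8,10-trimethyldodeca-2,4,6,8,10-pentaenal | O=C/C=C/C(C)=C/C=C/C(C)=C\C(C)=C\C
F6 | step 9 | rac-(2E,4E)-4-methyl-5-[(1S*,6S*)-3,5,6-trimethylcyclohexa-2,4-dien-1-yl]penta-2,4-dienal | O=C/C=C/C(C)=C/[C@@H]1[C@H](C)C(C)=CC(C)=C1.O=C/C=C/C(C)=C/[C@H]1[C@@H](C)C(C)=CC(C)=C1
F7 | step 9 | lithium aldolate of 13 and F6 (racemic ring, diastereomer mixture) | [Li+].[O-]C(/C=C/C(C)=C/[C@@H]1[C@H](C)C(C)=CC(C)=C1)C(C)c1oc(OC)c(C)c(=O)c1C.[Li+].[O-]C(/C=C/C(C)=C/[C@H]1[C@@H](C)C(C)=CC(C)=C1)C(C)c1oc(OC)c(C)c(=O)c1C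
F8 | step 9 | methanesulfonate of the aldol adduct F7 (racemic ring, diastereomer mixture) | CS(=O)(=O)OC(/C=C/C(C)=C/[C@@H]1[C@H](C)C(C)=CC(C)=C1)C(C)c1oc(OC)c(C)c(=O)c1C.CS(=O)(=O)OC(/C=C/C(C)=C/[C@H]1[C@@H](C)C(C)=CC(C)=C1)C(C)c1oc(OC)c(C)c(=O)c1C
F9 | step 11 | (1S,4R,5S,6R)-4-hydroxy-6-[(1E,3E,5E)-6-(6-methoxy-3,5-dimethyl-4-oxo-4H-pyran-2-yl)-2-methylhepta-1,3,5-trien-1-yl]-2,4,5-trimethylcyclohex-2-en-1-yl (S)-2-methoxy-2-phenylacetate | COc1oc(/C(C)=C/C=C/C(C)=C/[C@@H]2[C@H](C)[C@@](C)(O)C=C(C)[C@H]2OC(=O)[C@@H](OC)c2ccccc2)c(C)c(=O)c1C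
F10 | step 11 | (1R,4S,5R,6S)-4-hydroxy-6-[(1E,3E,5E)-6-(6-methoxy-3,5-dimethyl-4-oxo-4H-pyran-2-yl)-2-methylhepta-1,3,5-trien-1-yl]-2,4,5-trimethylcyclohex-2-en-1-yl (S)-2-methoxy-2-phenylacetate | COc1oc(/C(C)=C/C=C/C(C)=C/[C@H]2[C@@H](C)[C@](C)(O)C=C(C)[C@@H]2OC(=O)[C@@H](OC)c2ccccc2)c(C)c(=O)c1C
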